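**Retrosynthetic overview**

1. The strategy rests on the 14-membered carbocycle C1–C14, which carries one-carbon branches on C4, C8 and C12 (C18, C19, C20) and the three-carbon unit C15(C17)–C16 on C1. This is an uncut head-to-tail geranylgeranyl chain, so the ring is opened at C1–C2 and traced back to GGPP; a cembrene A synthase closes it and sets C1 (R).
2. Oxygen is then relayed round the ring of (R)-cembrene A. The isopropenyl group becomes the C16 acid, and the acid reaches C3=C4 (iodolactonisation, 3,4-epoxide, invertive hydrolysis at C4, six-membered lactone with free C4–OH).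
3. The C4–OH reaches C7=C8 (directed epoxidation, isomerisation to the C7-hydroxy C8=C19 alkene, oxidation and CBS reduction to 7R). C11=C12, the alkene that is left, is epoxidised last under reagent control.
4. Ring order: 14-membered carbocycle (step 3), six-membered lactone C16–O–C3 (step 6, reclosed in step 8), oxirane C11–C12 (step 14). C15 is set by equilibration (step 9).

Key step: step 3

Remark: cembrane numbering is used throughout (C1 ring CH bearing C15; C3 lactone O–CH; C4 carbinol carbon with C18; C7 CHOH; C8 with methylidene C19; C11–C12 epoxide with C20 on C12; C15, C16, C17 lactone CH, carbonyl and methyl). Compounds 7 to 15 are carried as C15 epimer pairs and 17 and 18 as mixtures at C7 and C8, so their SMILES carry no descriptor there; these centres are fixed in steps 9 and 13.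

Assumption: a recombinant class one cembrene A synthase whose product is the (R) enantiomer is used (such enzymes are known); the enantiomer of compound 6 is to be confirmed by rotation before it is carried on.

**Step 1**
Reactants: 1 (2E,6E,10E)-geranylgeraniol
Product: 2 (2E,6E,10E)-geranylgeranyl bromide
Conditions: PBr3 (0.4 equiv), Et2O, −10 °C; used crude
Reagents that add atoms: phosphorus tribromide, BrP(Br)Br
Why: Bromination of a primary allylic alcohol with PBr3 at low temperature goes through the phosphite ester and direct displacement at the CH2 group, so the 2E geometry and the position of the double bond are kept; no stereocentre is formed.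

**Step 2**
Reactants: 2 (2E,6E,10E)-geranylgeranyl bromide; 3 tris(tetrabutylammonium) hydrogen diphosphate
Product: 5 geranylgeranyl diphosphate (GGPP) trisammonium salt, via GGPP bis(tetrabutylammonium) salt 4 (not isolated)
Conditions: 3 (2 equiv), MeCN, rt; then Dowex 50W-X8 (NH4+ form), aq. NH4HCO3/i-PrOH; cellulose chromatography, lyophilisation
Reagents that add atoms: ammonium hydrogencarbonate, [NH4+].OC([O-])=O
Why: SN2 displacement of the primary allylic bromide by the diphosphate trianion in MeCN is the standard preparation of prenyl diphosphates, and cation exchange gives the ammonium salt that the enzyme accepts; no stereocentre is formed.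

**Step 3**
Reactants: 5 GGPP trisammonium salt
Product: 6 (R)-cembrene A, (1R,3E,7E,11E)-cembra-3,7,11,15-tetraene
Conditions: recombinant (R)-selective cembrene A synthase (class one diterpene cyclase), MgCl2, Tris·HCl pH 7.5, DTT, glycerol, 30 °C, pentane overlay
Reagents that add atoms: none
Why: The enzyme binds the diphosphate through its aspartate-rich motif and magnesium ions and ionises the C2–O bond, giving the C2–C3–C4 allyl cation held next to the distal C1=C15 double bond; C1 attacks C2, the new C1–C2 bond closes the ring, and the tertiary C15 cation loses a proton from C16 to leave the isopropenyl group. The closest known reaction type is the cation–olefin cyclisation of class one terpene synthases, and this conversion is what cembrene A synthases catalyse. The single ring is closed in a 14-membered Markovnikov mode in which C1 becomes a ring atom and C15 stays exocyclic (exo with respect to the attacked alkene), with the E geometry of the C3, C7 and C11 double bonds carried into the ring. The only new stereocentre, C1, is set by the active-site fold, which presents one face of the C1=C15 alkene to C2. The step needs 14-membered closure over smaller rings, no isomerisation of the allyl cation and a clean C16 deprotonation without water capture, and all three are secured by the enzyme pocket acting on its unmodified natural substrate.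

**Step 4**
Reactants: 6 (R)-cembrene A
Product: 8 (1R,3E,7E,11E,15RS)-cembra-3,7,11-trien-16-ol, via B-(cembratrien-16-yl)-9-BBN adduct 7 (not isolated)
Conditions: 9-BBN (1.1 equiv), THF, 0 °C to rt; then NaOH, H2O2, 0 °C
Reagents that add atoms: hydrogen peroxide, OO
Why: Hydroboration–oxidation: 9-BBN adds to the 1,1-disubstituted C15=C16 alkene much faster than to the three trisubstituted ring alkenes and puts boron on terminal C16, and oxidation keeps the C–O position; C15 forms without control and both epimers are carried to step 9.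

**Step 5**
Reactants: 8 (1R,3E,7E,11E,15RS)-cembra-3,7,11-trien-16-ol
Product: 10 (1R,3E,7E,11E,15RS)-cembra-3,7,11-trien-16-oic acid, via C16 aldehyde 9 (not isolated)
Conditions: TEMPO (0.2 equiv), PhI(OAc)2 (2.2 equiv), MeCN/H2O (1:1), rt
Reagents that add atoms: water, O
Why: TEMPO-catalysed oxoammonium oxidation with PhI(OAc)2 in aqueous MeCN takes a primary alcohol through the aldehyde hydrate to the acid and leaves trisubstituted alkenes alone; no stereocentre is formed.

**Step 6**
Reactants: 10 (1R,3E,7E,11E,15RS)-cembra-3,7,11-trien-16-oic acid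
Product: 11 (1R,3R,4S,7E,11E,15RS)-4-iodocembra-7,11-dien-16,3-olide
Conditions: I2 (3 equiv), NaHCO3, MeCN, 0 °C, dark
Reagents that add atoms: iodine, II
Why: Iodolactonisation: iodonium ions form reversibly on all three ring alkenes, but only the one on C3=C4 can be trapped by the carboxylate through a six-membered (6-exo) closure at C3, closure at C12 needing a seven-membered ring; anti addition across the E alkene ties C4 to C3, and the chair-like closure with the C1–C14 and C3–C4 bonds both equatorial (cis-bridged lactone) sets C3 as R from C1.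

**Step 7**
Reactants: 11 (1R,3R,4S,7E,11E,15RS)-4-iodocembra-7,11-dien-16,3-olide
Product: 13 methyl (1R,3R,4R,7E,11E,15RS)-3,4-epoxycembra-7,11-dien-16-oate, via iodohydrin methyl ester 12 (not isolated)
Conditions: K2CO3 (2 equiv), MeOH, 0 °C to rt
Reagents that add atoms: methanol, CO
Why: Methanolysis of the lactone frees the C3 alkoxide anti to the tertiary C4–I bond, and intramolecular Williamson closure (retention at C3, inversion at C4) gives the trans (3R,4R)-epoxide, the known conversion of iodolactones into epoxy esters; a C4–O lactone isomer, should any form in step 6, gives the same epoxide.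

**Step 8**
Reactants: 13 methyl (1R,3R,4R,7E,11E,15RS)-3,4-epoxycembra-7,11-dien-16-oate
Product: 15 (1R,3R,4S,7E,11E,15RS)-4-hydroxycembra-7,11-dien-16,3-olide, via diol methyl ester 14 (not isolated)
Conditions: HClO4 (cat., 3% aq.), THF/H2O, 0 °C; then PPTS (cat.), toluene, 40 °C
Reagents that add atoms: water, O
Why: Acid-catalysed epoxide hydrolysis takes water at the tertiary carbon C4 with inversion, so O3 and O4 end anti across the former E alkene in the (3R,4S)-diol, and the secondary C3–OH then closes the six-membered lactone on the ester by acid-catalysed transesterification while the tertiary C4–OH stays free.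

**Step 9**
Reactants: 15 (1R,3R,4S,7E,11E,15RS)-4-hydroxycembra-7,11-dien-16,3-olide
Product: 16 (1R,3R,4S,7E,11E,15S)-4-hydroxycembra-7,11-dien-16,3-olide
Conditions: t-BuOK (0.2 equiv), t-BuOH/THF, rt; AcOH quench; minor epimer recycled
Reagents that add atoms: none
Why: Thermodynamic epimerisation through the lactone enolate: C15 is the only stereocentre with an acidic hydrogen, and equilibrium should favour the epimer with the C17 methyl equatorial on the lactone and trans to the C1–C14 bond, which is 15S.

**Step 10**
Reactants: 16 (1R,3R,4S,7E,11E,15S)-4-hydroxycembra-7,11-dien-16,3-olide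
Product: 17 (1R,3R,4S,11E,15S)-7,8-epoxy-4-hydroxycembr-11-en-16,3-olide (trans epoxide; face not fixed)
Conditions: VO(acac)2 (5 mol%), t-BuOOH (1.5 equiv, decane), 2,6-lutidine, CH2Cl2, 0 °C
Reagents that add atoms: tert-butyl hydroperoxide, CC(C)(C)OO
Why: Hydroxyl-directed epoxidation: the vanadate ester of the tertiary C4–OH is bishomoallylic to C7=C8 and delivers the peroxide oxygen there, whereas C11=C12 has no hydroxyl within reach; the face of attack is left open because C8 becomes sp2 in step 11 and C7 is reset in steps 12 and 13.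

**Step 11**
Reactants: 17 (1R,3R,4S,11E,15S)-7,8-epoxy-4-hydroxycembr-11-en-16,3-olide
Product: 18 (1R,3R,4S,7RS,11E,15S)-4,7-dihydroxycembra-8(19),11-dien-16,3-olide
Conditions: Cp2TiCl2 (2.5 equiv), Mn dust, THF, rt; cold dilute HCl quench
Reagents that add atoms: none
Why: Titanocene monochloride-mediated epoxide isomerisation: Cp2TiCl (trivalent titanium) opens the epoxide by electron transfer to the tertiary C8 radical, and a second Cp2TiCl removes a hydrogen atom, preferentially from the C19 methyl, giving the titanium alkoxide of the C8=C19 exo-methylene allylic alcohol; the C8 radical has no alkene in 5-exo or 6-endo reach and the lactone is inert.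

**Step 12**
Reactants: 18 (1R,3R,4S,7RS,11E,15S)-4,7-dihydroxycembra-8(19),11-dien-16,3-olide
Product: 19 (1R,3R,4S,11E,15S)-4-hydroxy-7-oxocembra-8(19),11-dien-16,3-olide
Conditions: Dess–Martin periodinane (1.3 equiv), NaHCO3, CH2Cl2, 0 °C to rt
Reagents that add atoms: none
Why: Dess–Martin oxidation turns the secondary allylic C7–OH into the ketone while the tertiary C4–OH cannot be oxidised, which removes the uncontrolled C7 centre on purpose; a γ-hydroxy enone of this kind should stay on the open-chain side of the hemiketal equilibrium.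

**Step 13**
Reactants: 19 (1R,3R,4S,11E,15S)-4-hydroxy-7-oxocembra-8(19),11-dien-16,3-olide
Product: 20 (1R,3R,4S,7R,11E,15S)-4,7-dihydroxycembra-8(19),11-dien-16,3-olide
Conditions: (S)-2-methyl-CBS-oxazaborolidine (1 equiv), catecholborane (3 equiv), toluene, −78 °C; MeOH quench
Reagents that add atoms: none
Why: Corey–Bakshi–Shibata reduction: with the 2-substituted vinyl group at C8 as the large and the C6 methylene as the small carbonyl substituent, the (S)-oxazaborolidine delivers hydride to the face that gives the 7R alcohol (the sense that turns acetophenone into (R)-1-phenylethanol), and catecholborane at −78 °C touches neither lactone nor alkenes.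

**Step 14**
Reactants: 20 (1R,3R,4S,7R,11E,15S)-4,7-dihydroxycembra-8(19),11-dien-16,3-olide
Product: 21 (1R,3R,4S,7R,11S,12S,15S)-11,12-epoxy-4,7-dihydroxycembr-8(19)-en-16,3-olide (CNP0262409.1)
Conditions: L-series Shi ketone (1,2:4,5-di-O-isopropylidene-β-L-erythro-2,3-hexodiulo-2,6-pyranose, 0.3 equiv), KHSO5 (as the triple salt 2KHSO5·KHSO4·K2SO4), K2CO3, Bu4NHSO4, MeCN/dimethoxymethane, aq. Na2B4O7–Na2EDTA buffer (pH about 10), 0 °C
Reagents that add atoms: potassium peroxymonosulfate, [K+].OOS(=O)(=O)[O-]
Why: Shi asymmetric epoxidation: the chiral dioxirane reacts with the electron-rich trisubstituted C11=C12 alkene much faster than with the 1,1-disubstituted C8=C19 alkene, and the L-series ketone, the mirror image of the D-fructose catalyst that gives (R,R)-epoxides from E-trisubstituted alkenes, sets 11S and 12S through the spiro transition state under reagent control.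

**Compound list**

1 | (2E,6E,10E)-geranylgeraniol | CC(C)=CCC/C(C)=C/CC/C(C)=C/CC/C(C)=C/CO | starting material
2 | (2E,6E,10E)-geranylgeranyl bromide | CC(C)=CCC/C(C)=C/CC/C(C)=C/CC/C(C)=C/CBr | intermediate
3 | tris(tetrabutylammonium) hydrogen diphosphate | CCCC[N+](CCCC)(CCCC)CCCC.CCCC[N+](CCCC)(CCCC)CCCC.CCCC[N+](CCCC)(CCCC)CCCC.OP(=O)([O-])OP(=O)([O-])[O-] | starting material
4 | geranylgeranyl diphosphate, bis(tetrabutylammonium) hydrogen salt | CC(C)=CCC/C(C)=C/CC/C(C)=C/CC/C(C)=C/COP(=O)([O-])OP(=O)(O)[O-].CCCC[N+](CCCC)(CCCC)CCCC.CCCC[N+](CCCC)(CCCC)CCCC | intermediate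
5 | geranylgeranyl diphosphate (GGPP), trisammonium salt | CC(C)=CCC/C(C)=C/CC/C(C)=C/CC/C(C)=C/COP(=O)([O-])OP(=O)([O-])[O-].[NH4+].[NH4+].[NH4+] | intermediate
6 | (R)-cembrene A, (1R,3E,7E,11E)-cembra-3,7,11,15-tetraene | C1/C=C(C)/CC[C@@H](C(C)=C)C/C=C(C)/CC/C=C(C)/C1 | intermediate
7 | B-[(1R,3E,7E,11E,15RS)-cembra-3,7,11-trien-16-yl]-9-borabicyclo[3.3.1]nonane | C1/C=C(C)/CC[C@@H](C(C)CB2C3CCCC2CCC3)C/C=C(C)/CC/C=C(C)/C1 | intermediate
8 | (1R,3E,7E,11E,15RS)-cembra-3,7,11-trien-16-ol | C1/C=C(C)/CC[C@@H](C(C)CO)C/C=C(C)/CC/C=C(C)/C1 | intermediate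
9 | (1R,3E,7E,11E,15RS)-cembra-3,7,11-trien-16-al | C1/C=C(C)/CC[C@@H](C(C)C=O)C/C=C(C)/CC/C=C(C)/C1 | intermediate
10 | (1R,3E,7E,11E,15RS)-cembra-3,7,11-trien-16-oic acid | C1/C=C(C)/CC[C@@H](C(C)C(=O)O)C/C=C(C)/CC/C=C(C)/C1 | intermediate
11 | (1R,3R,4S,7E,11E,15RS)-4-iodocembra-7,11-dien-16,3-olide | C1/C=C(C)/CC[C@@H]2C[C@@H](OC(=O)C2C)[C@@](C)(I)CC/C=C(C)/C1 | intermediate
12 | methyl (1R,3R,4S,7E,11E,15RS)-3-hydroxy-4-iodocembra-7,11-dien-16-oate | C1/C=C(C)/CC[C@@H](C(C)C(=O)OC)C[C@@H](O)[C@@](C)(I)CC/C=C(C)/C1 | intermediate
13 | methyl (1R,3R,4R,7E,11E,15RS)-3,4-epoxycembra-7,11-dien-16-oate | C1/C=C(C)/CC[C@@H](C(C)C(=O)OC)C[C@H]2O[C@]2(C)CC/C=C(C)/C1 | intermediate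
14 | methyl (1R,3R,4S,7E,11E,15RS)-3,4-dihydroxycembra-7,11-dien-16-oate | C1/C=C(C)/CC[C@@H](C(C)C(=O)OC)C[C@@H](O)[C@@](C)(O)CC/C=C(C)/C1 | intermediate
15 | (1R,3R,4S,7E,11E,15RS)-4-hydroxycembra-7,11-dien-16,3-olide | C1/C=C(C)/CC[C@@H]2C[C@@H](OC(=O)C2C)[C@@](C)(O)CC/C=C(C)/C1 | intermediate
16 | (1R,3R,4S,7E,11E,15S)-4-hydroxycembra-7,11-dien-16,3-olide | C1/C=C(C)/CC[C@@H]2C[C@@H](OC(=O)[C@H]2C)[C@@](C)(O)CC/C=C(C)/C1 | intermediate
17 | (1R,3R,4S,11E,15S)-7,8-epoxy-4-hydroxycembr-11-en-16,3-olide (trans epoxide, face not fixed) | C1/C=C(C)/CC[C@@H]2C[C@@H](OC(=O)[C@H]2C)[C@@](C)(O)CCC3OC3(C)C1 | intermediate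
18 | (1R,3R,4S,7RS,11E,15S)-4,7-dihydroxycembra-8(19),11-dien-16,3-olide | C=C1CC/C=C(C)/CC[C@@H]2C[C@@H](OC(=O)[C@H]2C)[C@@](C)(O)CCC1O | intermediate
19 | (1R,3R,4S,11E,15S)-4-hydroxy-7-oxocembra-8(19),11-dien-16,3-olide | C=C1CC/C=C(C)/CC[C@@H]2C[C@@H](OC(=O)[C@H]2C)[C@@](C)(O)CCC1=O | intermediate
20 | (1R,3R,4S,7R,11E,15S)-4,7-dihydroxycembra-8(19),11-dien-16,3-olide | C=C1CC/C=C(C)/CC[C@@H]2C[C@@H](OC(=O)[C@H]2C)[C@@](C)(O)CC[C@H]1O | intermediate
21 | (1R,3R,4S,7R,11S,12S,15S)-11,12-epoxy-4,7-dihydroxycembr-8(19)-en-16,3-olide (CNP0262409.1) | C=C1CC[C@@H]2O[C@@]2(C)CC[C@@H]2C[C@@H](OC(=O)[C@H]2C)[C@@](C)(O)CC[C@H]1O | target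

**Step count and risks**

Total step count: 14. Longest linear sequence: 14 steps, from geranylgeraniol 1.

Steps most likely to fail:

Step 10. The epoxy alcohol may not survive. Under the Lewis-acidic vanadium conditions the C4–OH can add across the ring to C7 or C8 of the new epoxide (transannular etherification), and direction by a tertiary hydroxyl may be slow. The fallback gives up direction and the metal. It sets out from 16: the D-fructose-derived Shi ketone with a limiting amount of KHSO5 in the buffer of step 14 should epoxidise either ring alkene in the (R,R) sense. The (7R,8R)-epoxide F4 is separated from its 11,12-isomer and from recovered 16 and is isomerised with Cp2TiCl as in step 11. This gives 20 directly, because the C7–O bond of F4 already has the R configuration, so compounds 17 to 19 are bypassed and the route is rejoined at 20.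

Step 6. Capture of the iodonium may lose site or facial control (closure onto C12, or carboxylate delivery to the other face of C3=C4), or the tertiary iodide may eliminate before step 7. The fallback replaces neighbouring-group delivery by reagent control. It sets out from 10: the methyl ester F1 (Me3SiCHN2, MeOH/toluene) is mono-epoxidised with the L-series Shi ketone and limiting KHSO5, and the (3S,4S)-3,4-epoxy ester F2 is separated from the 7,8- and 11,12-isomers. Saponification (LiOH, THF/H2O) gives the epoxy acid F3; on careful acidification to pH 4 to 5 its carboxyl group should open C3 from the rear in a 6-exo SN2 closure (inversion at C3, C4–O kept), which returns the route to 15.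

Step 14. The chiral dioxirane may meet a mismatched face of the macrocycle, and the lactone may open at the basic pH. The fallback builds the oxirane in two steps with the opposite facial logic. It sets out from 20: NBS in aqueous THF at 0 °C should put bromine on the more exposed face of C11=C12 and water on C12 from the other side, giving the bromohydrin F5. K2CO3 in acetone then closes the C12–O bond onto C11 with inversion, so the epoxide oxygen ends on the face that a direct electrophilic oxidant disfavours, and the route comes back at 21.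

**Further compounds**

F1 | step 6 | methyl (1R,3E,7E,11E,15RS)-cembra-3,7,11-trien-16-oate | C1/C=C(C)/CC[C@@H](C(C)C(=O)OC)C/C=C(C)/CC/C=C(C)/C1
F2 | step 6 | methyl (1R,3S,4S,7E,11E,15RS)-3,4-epoxycembra-7,11-dien-16-oate | C1/C=C(C)/CC[C@@H](C(C)C(=O)OC)C[C@@H]2O[C@@]2(C)CC/C=C(C)/C1
F3 | step 6 | (1R,3S,4S,7E,11E,15RS)-3,4-epoxycembra-7,11-dien-16-oic acid | C1/C=C(C)/CC[C@@H](C(C)C(=O)O)C[C@@H]2O[C@@]2(C)CC/C=C(C)/C1
F4 | step 10 | (1R,3R,4S,7R,8R,11E,15S)-7,8-epoxy-4-hydroxycembr-11-en-16,3-olide | C1/C=C(C)/CC[C@@H]2C[C@@H](OC(=O)[C@H]2C)[C@@](C)(O)CC[C@H]3O[C@]3(C)C1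
F5 | step 14 | (1R,3R,4S,7R,11R,12S,15S)-11-bromo-4,7,12-trihydroxycembr-8(19)-en-16,3-olide | C=C1CC[C@@H](Br)[C@@](C)(O)CC[C@@H]2C[C@@H](OC(=O)[C@H]2C)[C@@](C)(O)CC[C@H]1O
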